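The data were generated by integration for an exercise, and the scatter is random.

The alder run, with 100 mM of X at 10 °C, loses Q at 0.0282 min⁻¹ as a fraction of the charge. The maple run, with 420 mM of X at 32 °C, loses it at 0.0288 min⁻¹. So I freeze the rate, a zero-order reading, at 0.0285 min⁻¹. The time one whole charge takes at that rate is the feed time, 35.1 min.

| flask | Q | X | temperature | remark | time |
|---|---|---|---|---|---|
| alder | 2.3 M | 100 mM | 10 °C | run made earlier |  |
| maple | 2.3 M | 420 mM | 32 °C | run made earlier |  |
| midnight | 2.3 M | 210 mM | 20 °C |  | 40 min |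
| noon | 2.3 M | 210 mM | 0 °C |  | 40 min |
| summer | 2.3 M | 210 mM | 40 °C |  | 40 min |

- alder (time / min: D / %, Q / %): 2.50: 0, 93.4; 8.00: 11.1, 76.3; 12.0: 20.1, 65.6; 20.0: 38.2, 40.5; 30.0: 58.6, 15.8; 40.0: 75.1, 0
- maple (time / min: D / %, Q / %): 2.00: 2.3, 92.6; 4.00: 6.7, 86.3; 6.00: 10.5, 79.3; 8.00: 11.0, 75.0; 12.0: 15.7, 64.1; 15.0: 19.8, 55.2

(readings scatter by 1 percentage point)

- given per volume of solution although it is solid: Q
- at the start none of Q is in solution
- what has only dissolved of Q counts as not reacted

- the flask that comes out highest in amount of D, in percent of the Q charged, or "all alike" when all lie within 1.5 percentage points (midnight / noon / summer / all alike)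
- D at the end, in percent of the Q charged, midnight
- D at the end, in percent of the Q charged, noon
- D at the end, in percent of the Q charged, summer

I hold two times against each other: this feed time and the asked 40 min. Their ratio is 0.877. Midnight, at 20 °C, is warmer than the alder run and cooler than the maple run, so I carry the feed time there, and midnight should lose its Q with 4.90 min to spare. Noon, at 0 °C, is colder than the alder run, and summer, at 40 °C, is hotter than the maple run, so I trust the feed time less in those two flasks. The alder run shows that Q lost is not the same as D made: at 40.0 min its Q reads 0%, yet 24.9% of the charge is not D.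

The forecast gives 64% for midnight, 76% for noon and 47% for summer, with noon highest: “I lean towards a temperature effect, which favours noon”.

    L ⇌ D (K = 2.40, k = 0.594 min⁻¹, Ea = 72.0 kJ mol⁻¹, ΔH = −52.0 kJ mol⁻¹)
    L + X ⇌ J + X, rate k2*[L]*[X] forward; the back reaction follows from the equilibrium constant (K = 0.322, k = 0.328 M⁻¹ min⁻¹, Ea = 68.0 kJ mol⁻¹, ΔH = −40.0 kJ mol⁻¹)
    L ⇌ E (K = 0.0770, k = 2.78 min⁻¹, Ea = 69.0 kJ mol⁻¹, ΔH = 1.00 kJ mol⁻¹)
    Q ⇌ L, rate k4*(cs4 - [L]) while solid is left; crystals form when [L] > cs4 (solubility = 1.80 M, k = 0.0443 min⁻¹)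
    (constants at 20 °C)

The flasks give 63.2% of D in midnight, 57.4% in noon and 30.0% in summer, so midnight is highest. At 40.0 min, against a feed time of 35.1 min, Q stands at 0% in midnight, 2.38% in noon and 11.7% in summer. For midnight at 10 min, the frozen rate gives Q as 71.5%, and that neighbour shows 68.2%. Noon still holds 30.7% as dissolved Q, L, at the stop. Left until 400 min, midnight stays at 63.2% of D, summer reaches 34.0%, and noon climbs to 84.1%, with L down to 7.36%.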